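The runs are simulated for substances that don't exist, noise included.

These flasks are slow: the dawn run took 48.0 h to bring left-handed product to 14.5% of the substrate charged.

| setting | noon | dawn | Wednesday's | Tuesday's |
|---|---|---|---|---|
| left-handed substrate | 0.087 M | 0.087 M | 0.087 M | 0.087 M |
| right-handed substrate | 0.087 M | 0.087 M | 0.087 M | 0.087 M |
| partner | 0.018 M | 0.047 M | 0.0200 M | 0.0696 M |
| catalyst | 0.17 mM | 0.17 mM | 0.17 mM | 0.17 mM |
| remark | run made earlier | run made earlier |  |  |
| time |  |  | 6.0 d | 3.0 d |

- noon (time / h: left-handed product / %, left-handed substrate / %): 12.0: 4.0, 46.1; 25.0: 5.0, 45.0; 40.0: 7.4, 43.5; 48.0: 6.4, 43.0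
- dawn (time / h: left-handed product / %, left-handed substrate / %): 6.00: 7.5, 45.5; 20.0: 12.7, 39.4; 30.0: 13.2, 34.5; 48.0: 14.5, 33.4

(scatter of a reading: 1 percentage point)

- which of the two ends with the higher amount of left-handed product, in percent of the left-handed substrate and right-handed substrate together charged ("neither" if they lie within 2 percentage points) (Wednesday's / Tuesday's / neither)
- left-handed product at the end, in percent of the left-handed substrate and right-handed substrate together charged, Wednesday's
- left-handed product at the end, in percent of the left-handed substrate and right-handed substrate together charged, Tuesday's

- catalyst is single-handed; left-handed substrate and right-handed substrate are mirror images of each other, charged as a racemate, each of them at the stated concentration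

Ines and Tom read these runs differently. Both first put partner in the product's currency, c(partner) / (c(left-handed substrate) + c(right-handed substrate)), which is 10.3% in the noon run and 27.0% in the dawn run.

Tom treats partner as the limiting reagent: even in Tuesday's, its 0.0696 M lies below the 0.087 M of left-handed substrate. Each partner, he says, ends in one left-handed product, and the runs were merely stopped early. His ceilings are therefore 40.0% for Tuesday's and 11.5% for Wednesday's, and he expects both flasks to come close to them.

Ines answers that the last readings hardly climb. The noon run went from 7.4% to 6.4%, and the dawn run rose 1.8 percentage points in 28.0 h, against a scatter of 1 point on each reading. So she freezes what stays nearly constant. Partner grew 2.61-fold between the runs, yet the last product reading divided by the partner charge went only from 0.619 to 0.537. Their mean, 0.578, is her yield on partner, the share of the partner charge that appears as left-handed product, read with catalyst at 0.17 mM.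

Multiplying it by each charge gives 23.1% for Tuesday's and 6.64% for Wednesday's. I commit to this reckoning, with Tuesday's ahead.

The forecast, a little apart from mine, also puts Tuesday's ahead, at 22% against 7.5% for Wednesday's, reading the runs “with partner exhausted and shared between enantiomers”.

The flasks give 22.3% for Tuesday's and 8.98% for Wednesday's, so Tuesday's is ahead.

    2 partner → self-condensation product (k = 2.70 × 10⁻⁵ M⁻¹ s⁻¹)
    catalyst ⇌ dormant form (K = 4.70, k = 5.30 × 10⁻⁶ s⁻¹)
    partner + catalyst + right-handed substrate → catalyst + right-handed product (k = 0.0450 M⁻² s⁻¹)
    partner + catalyst + left-handed substrate → catalyst + left-handed product (k = 0.720 M⁻² s⁻¹)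

Tuesday's yield on partner is 0.557, close to Ines's 0.578, while Wednesday's reaches 0.781, and it already stood at 0.699 at 3.00 d, higher than Tuesday's at that same time. Tom's view comes closest in Wednesday's left long: at 60.0 d, that flask holds 10.0%, a yield of 0.872, with partner at 0% of its charge, which is still below his ceiling; Tuesday's at 30.0 d holds 27.7%, a lower yield of 0.693. Now take a flask like Tuesday's with catalyst at 1.0 × 10⁻⁴ M. Its partner charge is unchanged, so the yield read at 0.17 mM again gives 23.1%. This flask gives 16.9%, a yield of 0.422, with 28% of its partner still there at 3.00 d.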